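- Do not carry a share from one charge of Sub to another: Wednesday's flask has turned 24.0% of its Sub into Prd at 84 min, but Friday's flask has the same charge of Rgt with half that Sub, so its share need not match.

| flask | Sub | Rgt | time |
|---|---|---|---|
| Thursday's | 0.0500 M | 0.0500 M |  |
| Wednesday's | 0.0500 M | 0.0250 M |  |
| Tuesday's | 0.0250 M | 0.0500 M |  |
| Friday's | 0.0250 M | 0.0250 M | 84 min |

| run | time / min | [Prd] / M |
|---|---|---|
| Thursday's run | 4.8 | 0.00584 |
| Thursday's run | 14 | 0.01343 |
| Thursday's run | 28 | 0.01989 |
| Thursday's run | 44 | 0.02402 |
| Thursday's run | 63 | 0.02683 |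
| Thursday's run | 84 | 0.02916 |
| Wednesday's run | 4.8 | 0.00195 |
| Wednesday's run | 14 | 0.00419 |
| Wednesday's run | 28 | 0.00749 |
| Wednesday's run | 44 | 0.00886 |
| Wednesday's run | 63 | 0.01077 |
| Wednesday's run | 84 | 0.01202 |
| Tuesday's run | 4.8 | 0.00412 |
| Tuesday's run | 14 | 0.00944 |
| Tuesday's run | 28 | 0.01378 |
| Tuesday's run | 44 | 0.01718 |
| Tuesday's run | 63 | 0.01892 |
| Tuesday's run | 84 | 0.02055 |

(scatter of a reading: 2 × 10⁻⁴ M)

- how the opening rate goes with [Sub] round the charge of the Thursday's run: the exponent of the rate at two percent of Sub gone to Prd (one fixed amount of Prd, the same in the runs compared)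
- how the opening rate goes with [Rgt] round the charge of the Thursday's run: the exponent of the rate at two percent of Sub gone to Prd
- Prd in the Friday's run at 84 min, as a share of the Sub charged

- Overall: Sub + Rgt -> Prd.
- Constant volume, constant temperature.
- Readings of a species count what is bound in complexes too.
- "The second partner" is Rgt.
- An order is taken over about fifteen percent of the charge, up and down.

- Two extreme flasks can be solved in the head. If you freeze [Rgt] at a constant value (the pseudo-first-order picture) and the rate goes with [Sub] to the first power, halving Sub scales Prd by 0.5 at every time, and Friday's share stays at 24.0%. This end is an idealisation, since each Prd formed uses up one Rgt. If the rate ignores [Sub], Friday's flask makes Wednesday's 0.01202 M, a share of 48.1%.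
- The real flask lies between them, and Tuesday's run against Thursday's shows where. At 84 min their ratio is 0.705. This number, Prd at a given time with half the Sub over Prd with the full Sub at equal [Rgt], is the halving factor.
- At the first reading the same ratio reads 0.705, so it is nearly constant in time, and you can freeze it.
- My reckoning carries it to the lower [Rgt]: Friday's Prd is the factor times Wednesday's, 0.00847 M, a share of 33.9%.
- The factor also gives the apparent order in [Sub], 0.504, since it equals 0.5 raised to that order. Wednesday's first reading against Thursday's gives 1.58 in [Rgt].
- The forecast says 0.5, 1.6 and 41%, a share above mine, on the ground that “the activity decays with time”.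
- The flask gives 0.45 in [Sub], 1.9 in [Rgt] and 38.2% for Friday's share.

    Sub + 2 Rgt → Prd + Rgt (34.68 L² mol⁻² min⁻¹)
    2 Sub → L (0.3336 L mol⁻¹ min⁻¹)
    Sub + Rgt ⇌ Sub.Rgt, settled at all times (12.30 L mol⁻¹)

- Friday's Prd over Wednesday's at 84 min makes the halving factor 0.794, larger than the frozen 0.705 and inside the two extremes. The joining of Sub + Rgt to Sub.Rgt is what holds the opening factor at Thursday's charge off 0.5. With the joining, Thursday's charge has an apparent order in [Sub] of 0.45, an opening factor of 0.732; in the simulated run without it the order is 1.0, an opening factor of 0.493.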